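The 4-pyranone ring is opened retrosynthetically at O1–C6 to a 3,5-dioxoester, and this chain is cut at C5–C6. The key step exploits the fact that ring carbons C2–C6 of the pyranone form a 1,3,5-tricarbonyl array (C2 ester carbon, C3–OCH3, C4 ketone, C5–CH3, C6 acyl carbon): one Lewis-acid-catalysed C-acylation of the bis(trimethylsilyl) dienol ether of methyl 2-methoxy-3-oxopentanoate with an (E)-β,γ-unsaturated ω-chloro acid chloride assembles the complete carbon skeleton. No base is involved, so the doubly activated C1' methylene between C6 and the C2'=C3' alkene stays untouched. The acid chloride arises from undec-10-yn-1-ol by methylalumination; cyclodehydration and thioacetate displacement complete the synthesis.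

Key step: step 9

Remark on the chemistry: the silyl enol ethers and the open-chain triketide are carried as mixtures of geometric isomers, tautomers and diastereomers; this is without consequence because every such centre ends as an sp2 ring carbon.

Step 1
Reactants: 1 undec-10-yn-1-ol
Product: 2 11-chloroundec-1-yne
Conditions: PPh3, CCl4, CH2Cl2, reflux
Reagents that add atoms: carbon tetrachloride, ClC(Cl)(Cl)Cl
Why: Appel reaction: the alkoxyphosphonium formed from PPh3/CCl4 is displaced by chloride in an SN2 step at the primary carbon, and the terminal alkyne is inert to these neutral conditions.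

Step 2
Reactants: 2 11-chloroundec-1-yne; 3 ethylene oxide
Product: 6 (E)-13-chloro-4-methyltridec-3-en-1-ol, via alkenyldimethylalane 4 (not isolated), via lithium alkenylalanate 5 (not isolated)
Conditions: Al(CH3)3 (2 equiv), Cp2ZrCl2 (0.25 equiv), CH2Cl2, 0 °C to rt; volatiles removed, hexane/THF; n-BuLi (1 equiv), −78 to 0 °C; ethylene oxide, 0 °C to rt; aq. HCl
Reagents that add atoms: trimethylaluminium, C[Al](C)C
Why: Negishi zirconium-catalysed carboalumination adds CH3 and Al syn across the terminal alkyne with Al on the terminal carbon, which fixes the E trisubstituted alkene, and the derived butyl alanate opens ethylene oxide by alkenyl transfer with retention of alkene geometry, while the primary chloride tolerates both organometallics at low temperature.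

Step 3
Reactants: 6 (E)-13-chloro-4-methyltridec-3-en-1-ol
Product: 8 (E)-13-chloro-4-methyltridec-3-enoic acid, via aldehyde 7 (not isolated)
Conditions: CrO3, H2SO4, H2O, acetone, 0 °C
Reagents that add atoms: water, O
Why: Jones oxidation: hexavalent chromium takes the primary alcohol to the aldehyde, whose hydrate should be oxidised on to the acid faster than the β,γ-alkene can move into conjugation at 0 °C, an established way from 3-alken-1-ols to 3-alkenoic acids.

Step 4
Reactants: 8 (E)-13-chloro-4-methyltridec-3-enoic acid
Product: 9 (E)-13-chloro-4-methyltridec-3-enoyl chloride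
Conditions: (COCl)2, DMF (cat.), CH2Cl2, 0 °C to rt; concentrate, use crude
Reagents that add atoms: oxalyl chloride, ClC(=O)C(=O)Cl
Why: Acid chloride formation through the Vilsmeier-type chloroiminium from (COCl)2/DMF runs without base and gives only gaseous by-products, so neither a ketene nor a conjugated alkene can form from the C2 methylene.

Step 5
Reactants: 10 methyl 3-oxopentanoate
Product: 11 methyl 2-diazo-3-oxopentanoate
Conditions: 4-acetamidobenzenesulfonyl azide, Et3N, MeCN, 0 °C to rt
Reagents that add atoms: 4-acetamidobenzenesulfonyl azide, CC(=O)Nc1ccc(cc1)S(=O)(=O)N=[N+]=[N-]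
Why: Regitz diazo transfer: the triethylammonium enolate of the β-ketoester attacks the terminal nitrogen of the sulfonyl azide and the adduct collapses to the stabilised α-diazo-β-ketoester and the sulfonamide.

Step 6
Reactants: 11 methyl 2-diazo-3-oxopentanoate
Product: 12 methyl 2-methoxy-3-oxopentanoate
Conditions: Rh2(OAc)4 (1 mol %), MeOH (excess), CH2Cl2, rt
Reagents that add atoms: methanol, CO
Why: Rhodium carbenoid O–H insertion: Rh2(OAc)4 (divalent rhodium) turns the diazo compound into an electrophilic carbenoid that the excess methanol traps through an oxonium ylide and proton shift, which should outpace Wolff rearrangement.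

Step 7
Reactants: 12 methyl 2-methoxy-3-oxopentanoate
Product: 13 methyl 2-methoxy-3-(trimethylsilyloxy)pent-2-enoate
Conditions: Me3SiCl, Et3N, toluene, rt; filter, concentrate
Reagents that add atoms: chlorotrimethylsilane, C[Si](C)(C)Cl
Why: Soft enolisation and O-silylation of a β-ketoester: the C2 proton between the two carbonyls is acidic enough for Et3N, and the enolate is silylated on the ketone oxygen to give the conjugated silyl enol ether.

Step 8
Reactants: 13 methyl 2-methoxy-3-(trimethylsilyloxy)pent-2-enoate
Product: 14 1,2-dimethoxy-1,3-bis(trimethylsilyloxy)penta-1,3-diene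
Conditions: LiN(iPr)2 (LDA), THF, −78 °C; Me3SiCl, −78 °C to rt; hexane, filter, concentrate
Reagents that add atoms: chlorotrimethylsilane, C[Si](C)(C)Cl
Why: Kinetic γ-deprotonation of the vinylogous ester at C4 and O-silylation of the dienolate on the ester oxygen, the standard two-stage preparation of 1,3-bis(silyloxy)-1,3-dienes from β-ketoesters.

Step 9
Reactants: 9 (E)-13-chloro-4-methyltridec-3-enoyl chloride; 14 1,2-dimethoxy-1,3-bis(trimethylsilyloxy)penta-1,3-diene
Product: 16 methyl (E)-17-chloro-2-methoxy-4,8-dimethyl-3,5-dioxoheptadec-7-enoate, via silyl enol ether 15 (not isolated)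
Conditions: Me3SiOSO2CF3 (0.2 equiv), CH2Cl2, −78 °C; then aq. NaHCO3, brief wash with 1 M HCl
Reagents that add atoms: none
Why: Me3SiOSO2CF3 activates the acid chloride as an acylium-type electrophile, the terminal carbon of the diene (future C5) adds to it, and chloride removes Me3Si from the resulting ester oxocarbenium, which releases Me3SiCl, regenerates the catalyst and leaves silyl enol ether 15 that aqueous work-up hydrolyses to the 3,5-dioxoester. The closest known reaction type is the Mukaiyama-type C-acylation of 1,3-bis(silyloxy)-1,3-dienes with acid chlorides, a flask version of the decarboxylative Claisen condensation of polyketide biosynthesis. No ring is closed, and the two sp3 centres created (C2 and C4 of 16) are left uncontrolled because both become sp2 ring carbons. The selectivity needed is attack through the terminal and not the central diene carbon, and on carbon and not on oxygen; the terminal carbon carries the largest HOMO coefficient and is unhindered, whereas the central carbon is fully substituted and flanked by two oxygenated carbons. Since neither amine nor alkoxide is present, the C2 methylene of 9 (future C1') cannot give a ketene or move the alkene into conjugation.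

Step 10
Reactants: 16 methyl (E)-17-chloro-2-methoxy-4,8-dimethyl-3,5-dioxoheptadec-7-enoate
Product: 17 6-[(E)-12-chloro-3-methyldodec-2-en-1-yl]-2,3-dimethoxy-5-methyl-4H-pyran-4-one
Conditions: PPh3, CCl4, THF, rt
Reagents that add atoms: none
Why: Appel-type cyclodehydration known for 3,5-dioxoesters: the C5 enol oxygen is activated as an oxyphosphonium leaving group, the ester carbonyl oxygen most plausibly closes the O1–C6 bond by 6-endo addition–elimination with loss of Ph3PO, and loss of the C2 proton gives the 2-methoxy-4-pyranone without any base that could deprotonate C1'.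

Step 11
Reactants: 17 6-[(E)-12-chloro-3-methyldodec-2-en-1-yl]-2,3-dimethoxy-5-methyl-4H-pyran-4-one
Product: 18 lehualide C
Conditions: KSC(O)CH3, NaI (cat.), DMF, 50 °C
Reagents that add atoms: potassium thioacetate, CC(=O)[S-].[K+]
Why: SN2 thioacetate displacement with Finkelstein catalysis: iodide converts the primary chloride into the iodide in situ and the soft, non-basic thioacetate anion substitutes it without touching the pyranone, its methoxy groups or the C1' methylene.

Compound list
1 | undec-10-yn-1-ol | OCCCCCCCCCC#C | starting material
2 | 11-chloroundec-1-yne | ClCCCCCCCCCC#C | intermediate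
3 | ethylene oxide (oxirane) | C1CO1 | starting material
4 | [(E)-11-chloro-2-methylundec-1-en-1-yl]dimethylalane (formed in the flask, not isolated) | C[Al](C)/C=C(\C)CCCCCCCCCCl | intermediate
5 | lithium butyl[(E)-11-chloro-2-methylundec-1-en-1-yl]dimethylaluminate (formed in the flask, not isolated) | [Li+].CCCC[Al-](C)(C)/C=C(\C)CCCCCCCCCCl | intermediate
6 | (E)-13-chloro-4-methyltridec-3-en-1-ol | OCC/C=C(\C)CCCCCCCCCCl | intermediate
7 | (E)-13-chloro-4-methyltridec-3-enal (formed in the flask, not isolated) | O=CC/C=C(\C)CCCCCCCCCCl | intermediate
8 | (E)-13-chloro-4-methyltridec-3-enoic acid | OC(=O)C/C=C(\C)CCCCCCCCCCl | intermediate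
9 | (E)-13-chloro-4-methyltridec-3-enoyl chloride | ClC(=O)C/C=C(\C)CCCCCCCCCCl | intermediate
10 | methyl 3-oxopentanoate | CCC(=O)CC(=O)OC | starting material
11 | methyl 2-diazo-3-oxopentanoate | CCC(=O)C(=[N+]=[N-])C(=O)OC | intermediate
12 | methyl 2-methoxy-3-oxopentanoate (racemic) | CCC(=O)C(OC)C(=O)OC | intermediate
13 | methyl 2-methoxy-3-(trimethylsilyloxy)pent-2-enoate (mixture of geometric isomers) | CCC(O[Si](C)(C)C)=C(OC)C(=O)OC | intermediate
14 | 1,2-dimethoxy-1,3-bis(trimethylsilyloxy)penta-1,3-diene (mixture of geometric isomers, one drawn) | C/C=C(\O[Si](C)(C)C)/C(OC)=C(/OC)O[Si](C)(C)C | intermediate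
15 | methyl (7E)-17-chloro-2-methoxy-4,8-dimethyl-5-oxo-3-(trimethylsilyloxy)heptadeca-2,7-dienoate (C2=C3 geometry undefined; formed in the flask, not isolated) | COC(=O)C(OC)=C(O[Si](C)(C)C)C(C)C(=O)C/C=C(\C)CCCCCCCCCCl | intermediate
16 | methyl (E)-17-chloro-2-methoxy-4,8-dimethyl-3,5-dioxoheptadec-7-enoate (mixture of diastereomers and enol forms) | COC(=O)C(OC)C(=O)C(C)C(=O)C/C=C(\C)CCCCCCCCCCl | intermediate
17 | 6-[(E)-12-chloro-3-methyldodec-2-en-1-yl]-2,3-dimethoxy-5-methyl-4H-pyran-4-one | COc1oc(C/C=C(\C)CCCCCCCCCCl)c(C)c(=O)c1OC | intermediate
18 | lehualide C, S-[(E)-12-(5,6-dimethoxy-3-methyl-4-oxo-4H-pyran-2-yl)-10-methyldodec-10-en-1-yl] ethanethioate | COc1oc(C/C=C(\C)CCCCCCCCCSC(C)=O)c(C)c(=O)c1OC | target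

Total step count: 11.
Longest linear sequence: 7 steps (steps 1–4 and 9–11 from 1; equally steps 5–8 and 9–11 from 10).

Steps most likely to fail

Step 9. C-acylation may lose out to O-acylation of the diene or to protodesilylation of the diene by adventitious acid, and the Lewis acid may draw the β,γ-alkene of the acyl donor into conjugation. The fallback makes the same C5–C6 bond at the aldehyde oxidation level. It sets out from alcohol 6 and diene 14. Dess–Martin periodinane (NaHCO3, CH2Cl2, 0 °C) should convert 6 into aldehyde 7, which is used at once. A Mukaiyama aldol addition of 14 through its terminal carbon (BF3·OEt2, CH2Cl2, −78 °C) should then give methyl (E)-17-chloro-5-hydroxy-2-methoxy-4,8-dimethyl-3-oxoheptadec-7-enoate F1. Dess–Martin oxidation of the C5 carbinol of F1 brings the route back at triketide 16.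

Step 10. After activation of the enol oxygen, chloride substitution or enolisation toward C1' with alkene migration may compete with ring closure through the ester oxygen. The fallback separates ring closure from methylation and sets out from triketide 16. DBU in toluene at rt should lactonise the diketone enolate onto the ester to give 6-[(E)-12-chloro-3-methyldodec-2-en-1-yl]-4-hydroxy-3-methoxy-5-methyl-2H-pyran-2-one F2. CH3OSO2CF3 in CH2Cl2 should then methylate the lactone carbonyl oxygen, and loss of the hydroxyl proton brings the route back at pyranone 17.

Step 3. Acid-promoted migration of the β,γ-alkene into conjugation at the aldehyde stage, or oxidative cleavage, may erode the acid. The fallback splits the oxidation into two neutral stages and sets out from alcohol 6. Dess–Martin periodinane (NaHCO3, CH2Cl2, 0 °C) should give aldehyde 7, this time isolated crude. Pinnick oxidation (NaClO2, NaH2PO4, 2-methyl-2-butene, t-BuOH/H2O) should then give acid 8, where the route resumes. No compound outside the compound list is made (F0).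

Further compounds
F1 | step 9 | methyl (E)-17-chloro-5-hydroxy-2-methoxy-4,8-dimethyl-3-oxoheptadec-7-enoate (mixture of diastereomers) | COC(=O)C(OC)C(=O)C(C)C(O)C/C=C(\C)CCCCCCCCCCl
F2 | step 10 | 6-[(E)-12-chloro-3-methyldodec-2-en-1-yl]-4-hydroxy-3-methoxy-5-methyl-2H-pyran-2-one | COc1c(O)c(C)c(C/C=C(\C)CCCCCCCCCCl)oc1=O
F0 | step 3 | none | none
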